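## Analysis of the target

The target 28 is a C2-symmetric dimer of a 7-hydroxyisoflavan: each half is a chroman (ring A fused to the heterocycle O1–C2–C3–C4) that carries ring B at C3, and the two ring B units are joined by a single oxygen between their C4' carbons. Each ring B has three neighbouring oxygens that are all different, a methyl ether at C2', a free hydroxyl at C3' and the diaryl ether oxygen at C4', and C1', next to C2', is bonded to C3. The only stereocentres are the two C3 atoms, both R; they are remote from each other, so each must be set independently, and any error appears as the (R,S) diastereomer. C3 is a benzylic tertiary C–H centre with no heteroatom on it, so it must be set in a C–C bond-forming event. Sensitive points are the four phenols, the electron-rich rings (oxidation) and the benzylic C3–H once an acidifying group sits next to it. The hard parts are placing carbon regioselectively at C1' of a 1,2,3-trioxygenated ring, telling three contiguous oxygens apart, and running one stereoselective event twice in one molecule. The strategy rests on one feature: C1' is ortho to the C2' oxygen, and the other ortho position of that oxygen, C3', is already oxygenated. An allyl group bound to the C2' oxygen can therefore be passed to C1' by a [3,3] shift, and the oxygen freed is the one that must become the methyl ether.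

## Retrosynthetic reasoning

**28 from 27.** The four phenols (C7–OH on each ring A, C3'–OH on each ring B) are masked as benzyl ethers and released together in the last step. Benzyl is chosen because it survives base, hydride, heat and mild acid and leaves under neutral hydrogenolysis, which does not touch the diaryl ether or the chroman.

**27 from 26, and 26 from 25.** Both O1–C2 bonds are cut. The heterocycles are closed last, by intramolecular Mitsunobu etherification of a ring A phenol with a primary alcohol, because this needs only a CH2OH group at C2 and does not involve C3. The ring A phenols of 26 are released from the methoxymethyl acetals of 25 under conditions that spare benzyl and methyl ethers.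

**25 from 23, and 23 from 22.** The C2 hydroxymethyl groups are the remnant of E-propenyl groups, cut at the alkene and reduced in the same flask, so C3 never sits beside a carbonyl group in an isolated compound. The C2' methyl ethers come from the phenols that the key step sets free; this is how the three ring B oxygens are differentiated without extra protecting-group steps.

**22 from 19 (key disconnection).** Both C3–C1' bonds are cut. In 19 each C2' oxygen carries an (R,E)-configured 5-arylpent-3-en-2-yl group. A [3,3] shift moves its alkene terminus to C1', makes C3 with ring A already attached through C4, and leaves a propenyl group as the handle for C2. Cutting here solves regiochemistry (the group can only settle at the one ortho position that can enolise) and stereochemistry (transferred from a carbinol centre that is easy to make) in one step, twice.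

**19 from 18 and 17, and 18 from 8 and 17.** The two aryl–O–C(carbinol) bonds are cut one after the other. Each is made by Mitsunobu etherification of a phenol with one molecule of the (S)-allylic alcohol 17, which inverts the carbinol centre to R. Attaching both units to the preformed core 8 keeps ring B achiral and symmetrical until the chirality is introduced. Working in two stages lets each stage run with close to one equivalent of the valuable alcohol. The mono-ether 18 and the bis-ether 19 differ by a free phenol, so 19 enters the key step free of half-etherified material.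

**17 from 16, and 16 from 14 and 13.** The E-alkene comes from hydroxyl-directed trans-reduction of the propargylic alcohol 16, which fixes the geometry completely; this matters because the Z geometry would deliver the opposite C3 configuration from the same ether centre. The bond between the future C4 and the alkyne is cut, giving (S)-but-3-yn-2-ol 14 as the source of chirality and the ring A benzylic bromide 13. Bromide 13 goes back through alcohol 12 and aldehyde 11 to the monobenzyl ether 10 and 2,4-dihydroxybenzaldehyde 9, whose hydrogen-bonded 2-hydroxyl allows the 4-hydroxyl to be benzylated first.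

**8 from 7; 7 from 6 and 5; both from 2 and 1.** The C2' hydroxyls of 8 are traced to aryl bromides in 7, and the central diaryl ether is cut into phenol 6 and boronic acid 5. Both come from one precursor, the dibromide 2 made from 2,6-dibromophenol 1. The phenol oxygen of 1 becomes the C3' benzyl ether, one bromine becomes the ether link and the other becomes the C2' oxygen, so the substitution pattern of 1 fixes the 1,2,3-pattern. No protecting group is needed, because the copper-mediated coupling of 5 with 6 leaves aryl bromides untouched.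

## Alternatives that were turned down

Alternative 1: enzymatic Baeyer–Villiger desymmetrisation.
- Disconnection: the C2–O bond of each half is traced to the bis(β-aryl-γ-butyrolactone) A2, which comes from the achiral bis(3-arylcyclobutanone) A1.
- Forward key step: a flavin-dependent monooxygenase inserts oxygen into one of the two enantiotopic acyl–methylene bonds of each four-membered ketone of A1.
- For: both stereocentres come from an achiral precursor under catalyst control at ambient temperature, and 3-arylcyclobutanones are a favourable substrate class for these enzymes.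
- Against: A1 already needs carbon at C1' of ring B, so the regiochemical problem is only moved, and a four-membered ring must be built on it. A1 is a large lipophilic dimer whose aryl group has an ortho methoxy group next to the cyclobutanone, so fit in the active site and turnover at both sites are uncertain. A2 still lacks ring A: the lactone carbonyl must be bonded to C4a and deoxygenated to the C4 methylene before O1–C2 can be closed, which adds several operations per half.
- Comparison: on stereocontrol this alternative is probably stronger, since it does not depend on a high-temperature step. The chosen route offers instead that 22 carries every carbon of the skeleton, including ring A, directly after the key step.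

Alternative 2: bis-isoflavylium formation and reduction.
- Disconnection: both C4–C4a and both O1–C2 bonds are cut, leading to the bis(enaminal) A3 and two molecules of resorcinol A4.
- Forward key step: under strong acid, C4 of A4 attacks the iminium carbon of A3 and the adjacent phenol oxygen closes onto the aldehyde with loss of water, giving the bis(7-hydroxyisoflavylium) dichloride A5.
- For: four bonds and two rings form in one operation, ring A needs no protection, and the regiochemistry of A4 gives the 7-hydroxyl automatically. In ring construction and step count this alternative is stronger.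
- Against: A5 is planar at C3, so both stereocentres are postponed to a reduction sequence. Hydride addition gives the bis(isoflav-3-ene) A6, and a double asymmetric hydrogenation of two unfunctionalised trisubstituted alkenes must follow. Each alkene bears an aryl group twisted by its ortho methoxy substituent, and free phenols are present, so facial selection rests on the catalyst alone and must succeed twice. A3 also needs a two-carbon acid side chain at C1' before formylation.
- Comparison: the chosen route is longer but sets C3 together with the C3–C1' bond, from stereochemical information carried in the substrate.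

Alternative 3: conjunctive coupling.
- Disconnection: C3–C1' and C4–C4a of each half are cut at once, leading to the ring B bis(boronate) A7, vinyllithium A8 and the ring A aryl triflate A9.
- Forward key step: A7 and A8 form a bis(vinyl ate complex); under Pd(OAc)2 with a chiral bisphosphine ligand the aryl group of A9 adds to the vinyl terminus while ring B migrates from boron to carbon, giving the bis(secondary benzylic boronate) A10.
- For: two skeletal bonds and one stereocentre per half form in a single enantioselective catalytic step. In bonds formed per step this alternative is stronger.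
- Against: the migrating ring B has an ortho methoxy group and A9 an ortho acetal oxygen, and ortho substitution on both partners slows ate formation and migration and favours direct cross-coupling. A7 needs boron at C1' of the diaryl ether core, which nothing in the structure directs against C5' or the benzylic positions. A10 carries boron where C2 must be, so a one-carbon homologation at a hindered secondary benzylic boronate is needed before oxidation.
- Comparison: the chosen route gets the C1' regiochemistry from the position of an oxygen, and its key step needs no catalyst matching.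

Key step: step 14

Remark on the chemistry: 1, 9 and 14 (and the enantiomer of 14 used in one fallback) are taken to be commercially available. The two ether bonds to the core are made in two separate steps with one molecule of 17 each, and every later two-directional step is run with a modest excess of the reagents so that both halves react.

## Route

Step 1
Reactants: 1 2,6-dibromophenol
Product: 2 2-(benzyloxy)-1,3-dibromobenzene
Conditions: BnBr, K2CO3, DMF, rt
Reagents that add atoms: benzyl bromide, BrCc1ccccc1
Why: Williamson etherification; the doubly ortho-brominated phenol is acidic enough for carbonate, and the unhindered benzylic bromide reacts despite the flanking bromines.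

Step 2
Reactants: 2 2-(benzyloxy)-1,3-dibromobenzene
Product: 5 [2-(benzyloxy)-3-bromophenyl]boronic acid, via [2-(benzyloxy)-3-bromophenyl]lithium 3 (not isolated), via lithium aryl(triisopropoxy)borate 4 (not isolated)
Conditions: n-BuLi (1.0 equiv), THF, −78 °C; B(OiPr)3, −78 °C to rt; 1 M HCl
Reagents that add atoms: triisopropyl borate, CC(C)OB(OC(C)C)OC(C)C; water, O
Why: Bromine–lithium exchange at −78 °C is far faster than benzylic deprotonation and stops after one bromine because the aryllithium deactivates the ring toward a second exchange. Borate trapping and hydrolysis give the boronic acid.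

Step 3
Reactants: 5 [2-(benzyloxy)-3-bromophenyl]boronic acid (one third of the material)
Product: 6 2-(benzyloxy)-3-bromophenol
Conditions: 30% H2O2, NaOH, THF/H2O, 0 °C to rt; then dilute HCl
Reagents that add atoms: hydrogen peroxide, OO
Why: Ipso-oxidation of an arylboronic acid (hydroperoxide adds to boron, the aryl group shifts from boron to oxygen); the aryl bromide and the benzyl ether are inert.

Step 4
Reactants: 6 2-(benzyloxy)-3-bromophenol; 5 [2-(benzyloxy)-3-bromophenyl]boronic acid (twofold amount)
Product: 7 1,1'-oxybis[2-(benzyloxy)-3-bromobenzene]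
Conditions: Cu(OAc)2 (1.0 equiv), pyridine, 4 Å MS, CH2Cl2, dry air, rt
Reagents that add atoms: none
Why: Chan–Lam O-arylation; at room temperature Cu(OAc)2 does not insert into aryl–bromine bonds, so both bromides are kept. Adventitious oxidation of 5 to 6 is harmless because the ether is symmetrical and the phenol so formed gives the same product.

Step 5
Reactants: 7 1,1'-oxybis[2-(benzyloxy)-3-bromobenzene]
Product: 8 3,3'-oxybis[2-(benzyloxy)phenol]
Conditions: Pd2(dba)3 (2 mol %), tBuXPhos (8 mol %), KOH (6 equiv), 1,4-dioxane/H2O 1:1, 100 °C; then 1 M HCl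
Reagents that add atoms: potassium hydroxide, [K+].[OH-]
Why: Palladium-catalysed hydroxylation of aryl bromides with hydroxide (Buchwald-type C–O coupling); benzyl and diaryl ethers are stable to aqueous base. The phenoxide formed first cannot cyclise onto the second ring because that would require an impossibly strained meta-bridged ring.

Step 6
Reactants: 9 2,4-dihydroxybenzaldehyde
Product: 10 4-(benzyloxy)-2-hydroxybenzaldehyde
Conditions: BnBr (1.05 equiv), NaHCO3, MeCN, 80 °C
Reagents that add atoms: benzyl bromide, BrCc1ccccc1
Why: Regioselective Williamson etherification; the 2-hydroxyl is held in a hydrogen bond to the aldehyde, while the 4-hydroxyl, a vinylogous acid, is deprotonated by weak base and alkylated.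

Step 7
Reactants: 10 4-(benzyloxy)-2-hydroxybenzaldehyde
Product: 11 4-(benzyloxy)-2-(methoxymethoxy)benzaldehyde
Conditions: MOMCl, iPr2NEt, CH2Cl2, 0 °C to rt
Reagents that add atoms: chloromethyl methyl ether, COCCl
Why: Acetal protection of the remaining phenol with a highly reactive alkylating agent; the acetal is orthogonal to benzyl and is removed later by mild acid.

Step 8
Reactants: 11 4-(benzyloxy)-2-(methoxymethoxy)benzaldehyde
Product: 12 [4-(benzyloxy)-2-(methoxymethoxy)phenyl]methanol
Conditions: NaBH4, MeOH/THF, 0 °C
Reagents that add atoms: none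
Why: Borohydride reduction of an aryl aldehyde; ethers and acetal are untouched.

Step 9
Reactants: 12 [4-(benzyloxy)-2-(methoxymethoxy)phenyl]methanol
Product: 13 4-(benzyloxy)-1-(bromomethyl)-2-(methoxymethoxy)benzene
Conditions: CBr4, PPh3, CH2Cl2, 0 °C; filtered and used at once
Reagents that add atoms: carbon tetrabromide, BrC(Br)(Br)Br
Why: Appel bromination under neutral conditions, which spares the acid-labile acetal. The electron-rich benzylic bromide is not stored.

Step 10
Reactants: 14 (S)-but-3-yn-2-ol; 13 4-(benzyloxy)-1-(bromomethyl)-2-(methoxymethoxy)benzene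
Product: 16 (2S)-5-[4-(benzyloxy)-2-(methoxymethoxy)phenyl]pent-3-yn-2-ol, via bis(bromomagnesium) alkynyl alkoxide 15 (not isolated)
Conditions: EtMgBr (2.05 equiv), THF, 0 to 40 °C; CuCl (10 mol %); then 13, THF, 50 °C; aq. NH4Cl
Reagents that add atoms: none
Why: Copper-catalysed alkylation of an alkynylmagnesium halide with a benzylic bromide, the classical coupling of propargylic alcohol dianions; the magnesium alkoxide is a poor nucleophile, so the carbon terminus reacts. The carbinol centre is not involved and stays S.

Step 11
Reactants: 16 (2S)-5-[4-(benzyloxy)-2-(methoxymethoxy)phenyl]pent-3-yn-2-ol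
Product: 17 (2S,3E)-5-[4-(benzyloxy)-2-(methoxymethoxy)phenyl]pent-3-en-2-ol
Conditions: NaAlH2(OCH2CH2OMe)2 (Red-Al), THF, 0 °C to rt; aq. KNaC4H4O6 (potassium sodium tartrate)
Reagents that add atoms: none
Why: Hydroxyl-directed trans-hydroalumination of a propargylic alcohol; the alkoxyaluminate delivers hydride within a cyclic vinylalanate, and protonolysis gives only the E-alkene. Aryl ethers and the acetal are inert to the hydride.

Step 12
Reactants: 8 3,3'-oxybis[2-(benzyloxy)phenol]; 17 (2S,3E)-5-[4-(benzyloxy)-2-(methoxymethoxy)phenyl]pent-3-en-2-ol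
Product: 18 2-(benzyloxy)-3-[2-(benzyloxy)-3-{[(2R,3E)-5-[4-(benzyloxy)-2-(methoxymethoxy)phenyl]pent-3-en-2-yl]oxy}phenoxy]phenol
Conditions: PPh3 (1.2 equiv), DIAD (1.2 equiv, slow addition), THF, 0 °C to rt; 8 and 17 in equimolar amounts
Reagents that add atoms: none
Why: Mitsunobu etherification of one of the two equivalent phenols: the phenoxide displaces the alkoxyphosphonium group by SN2, which inverts the carbinol centre from S to R. The phenols are remote and react independently, so the mono-ether should be the main component of a statistical mixture that is separable on silica, because 8, 18 and 19 differ by one free phenol each. The bis-ether 19 formed beside it is the product of step 13 and is added to it, and recovered 8 is returned, so the statistics cost no 17.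

Step 13
Reactants: 18 2-(benzyloxy)-3-[2-(benzyloxy)-3-{[(2R,3E)-5-[4-(benzyloxy)-2-(methoxymethoxy)phenyl]pent-3-en-2-yl]oxy}phenoxy]phenol; 17 (2S,3E)-5-[4-(benzyloxy)-2-(methoxymethoxy)phenyl]pent-3-en-2-ol
Product: 19 1,1'-oxybis{2-(benzyloxy)-3-[(2R,3E)-5-[4-(benzyloxy)-2-(methoxymethoxy)phenyl]pent-3-en-2-yl]oxybenzene}
Conditions: PPh3 (1.5 equiv), DIAD (1.5 equiv, slow addition), THF, 0 °C to rt; 17 in 1.3-fold amount
Reagents that add atoms: none
Why: Second Mitsunobu etherification, on the remaining phenol, again by SN2 with inversion from S to R, so both ether centres of 19 are R; the ether made in step 12 carries no acidic or hydroxyl group and is a spectator. The alkene is not conjugated to an arene, so ionisation of the allylic oxyphosphonium ion is not favoured.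

Step 14
Reactants: 19 1,1'-oxybis{2-(benzyloxy)-3-[(2R,3E)-5-[4-(benzyloxy)-2-(methoxymethoxy)phenyl]pent-3-en-2-yl]oxybenzene}
Product: 22 3,3'-oxybis{2-(benzyloxy)-6-[(2S,3E)-1-[4-(benzyloxy)-2-(methoxymethoxy)phenyl]pent-3-en-2-yl]phenol}, via bis(cyclohexa-2,4-dienone) 20 (not isolated), via bis(trimethylsilyl ether) 21 (not isolated)
Conditions: BSA (N,O-bis(trimethylsilyl)acetamide, 6 equiv), PhNEt2 (degassed), 185 °C, sealed tube, Ar; then K2CO3, MeOH, rt
Reagents that add atoms: none
Why: Each aryl allyl ether unit undergoes a concerted suprafacial [3,3]-sigmatropic shift (aromatic Claisen rearrangement; the closest known reaction type is the thermal ortho-Claisen rearrangement of enantioenriched secondary E-allyl aryl ethers with 1,3-chirality transfer): the O–C bond to the carbinol carbon breaks while the alkene terminus bonds to C1', and the dienone 20 enolises to the phenol, which BSA silylates at once to 21. No ring is closed. Each new stereocentre (the future C3) is controlled by the carbinol centre of its own ether unit: with the C–O bond perpendicular to the alkene and the methyl group pseudo-equatorial (carbinol hydrogen eclipsing the alkene, least allylic strain), the new C–C bond forms on the alkene face that the oxygen leaves, which turns the R ether centre and the E-alkene into the S benzylic centre and an E-propenyl group. Because C1' becomes planar again, chair and boat arrangements give the same centre, so only the pseudo-axial-methyl path erodes it, and that path is marked by a Z-propenyl group. The regioselectivity needed is C1' over C3' and C5': attack at the benzyloxy-bearing C3' gives a dienone that cannot enolise and can only revert or pass the group on to C5', whereas attack at C1' is made irreversible by enolisation. Silylation keeps the new phenol from the phenol-mediated abnormal Claisen isomerisation known for alkyl-substituted allyl groups and from acid catalysis of ether ionisation. The two ether units are remote and react independently, so the second shift needs nothing that the first does not.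

Step 15
Reactants: 22 3,3'-oxybis{2-(benzyloxy)-6-[(2S,3E)-1-[4-(benzyloxy)-2-(methoxymethoxy)phenyl]pent-3-en-2-yl]phenol}
Product: 23 1,1'-oxybis{2-(benzyloxy)-4-[(2S,3E)-1-[4-(benzyloxy)-2-(methoxymethoxy)phenyl]pent-3-en-2-yl]-3-methoxybenzene}
Conditions: MeI, K2CO3, DMF, rt to 40 °C
Reagents that add atoms: iodomethane, CI
Why: Williamson methylation of the two phenols released in step 14, with the smallest electrophile for a flanked hydroxyl. Carbonate is far too weak to deprotonate the benzylic–allylic C–H, so the stereocentres are safe.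

Step 16
Reactants: 23 1,1'-oxybis{2-(benzyloxy)-4-[(2S,3E)-1-[4-(benzyloxy)-2-(methoxymethoxy)phenyl]pent-3-en-2-yl]-3-methoxybenzene}
Product: 25 (2R,2'R)-2,2'-{oxybis[3-(benzyloxy)-2-methoxy-4,1-phenylene]}bis{3-[4-(benzyloxy)-2-(methoxymethoxy)phenyl]propan-1-ol}, via bis(1,2,4-trioxolane) 24 (not isolated)
Conditions: O3, CH2Cl2, −78 °C (Sudan Red 7B as end-point indicator); then NaBH4, MeOH, −78 to 0 °C
Reagents that add atoms: ozone, [O-][O+]=O
Why: Ozonolysis with reductive work-up; the alkenes react far faster than the arenes, and the indicator dye stops the ozone feed at the end point. Borohydride reduces the ozonide and the transient α-aryl aldehyde in the cold faster than the aldehyde can enolise, so C3 keeps its arrangement (the descriptor becomes R only because C2 now bears oxygen).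

Step 17
Reactants: 25 (2R,2'R)-2,2'-{oxybis[3-(benzyloxy)-2-methoxy-4,1-phenylene]}bis{3-[4-(benzyloxy)-2-(methoxymethoxy)phenyl]propan-1-ol}
Product: 26 (2R,2'R)-2,2'-{oxybis[3-(benzyloxy)-2-methoxy-4,1-phenylene]}bis{3-[4-(benzyloxy)-2-hydroxyphenyl]propan-1-ol}
Conditions: 3 M aq. HCl (cat.), MeOH/THF, 45 °C
Reagents that add atoms: none
Why: Acid-catalysed methanolysis of the two aryl methoxymethyl acetals; benzyl, methyl and diaryl ethers and the primary alcohols are stable, and no cation can form at C3.

Step 18
Reactants: 26 (2R,2'R)-2,2'-{oxybis[3-(benzyloxy)-2-methoxy-4,1-phenylene]}bis{3-[4-(benzyloxy)-2-hydroxyphenyl]propan-1-ol}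
Product: 27 (3R,3'R)-3,3'-{oxybis[3-(benzyloxy)-2-methoxy-4,1-phenylene]}bis[7-(benzyloxy)-3,4-dihydro-2H-chromene]
Conditions: PPh3, DIAD, THF (high dilution), 0 °C to rt
Reagents that add atoms: none
Why: Twofold intramolecular Mitsunobu etherification; each ring A phenoxide displaces the primary alkoxyphosphonium group in a 6-exo-tet closure, forming O1–C2. The ring A phenols are the only acidic groups present, and C3 is a spectator.

Step 19
Reactants: 27 (3R,3'R)-3,3'-{oxybis[3-(benzyloxy)-2-methoxy-4,1-phenylene]}bis[7-(benzyloxy)-3,4-dihydro-2H-chromene]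
Product: 28 (3R,3'R)-3,3'-[oxybis(3-hydroxy-2-methoxy-4,1-phenylene)]bis(3,4-dihydro-2H-chromen-7-ol)
Conditions: H2 (1 atm), Pd/C (10%), EtOAc/MeOH, rt
Reagents that add atoms: none
Why: Hydrogenolysis of the four benzyl aryl ethers; the diaryl ether, the methyl ethers and the chroman C–O bonds are not benzylic C–O bonds and stay intact, and C3 is untouched.

## Compound list

1 | 2,6-dibromophenol | Oc1c(Br)cccc1Br | starting material
2 | 2-(benzyloxy)-1,3-dibromobenzene | Brc1cccc(Br)c1OCc1ccccc1 | intermediate
3 | [2-(benzyloxy)-3-bromophenyl]lithium | [Li]c1cccc(Br)c1OCc1ccccc1 | intermediate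
4 | lithium [2-(benzyloxy)-3-bromophenyl]tri(propan-2-yloxy)borate | [Li+].CC(C)O[B-](OC(C)C)(OC(C)C)c1cccc(Br)c1OCc1ccccc1 | intermediate
5 | [2-(benzyloxy)-3-bromophenyl]boronic acid | OB(O)c1cccc(Br)c1OCc1ccccc1 | intermediate
6 | 2-(benzyloxy)-3-bromophenol | Oc1cccc(Br)c1OCc1ccccc1 | intermediate
7 | 1,1'-oxybis[2-(benzyloxy)-3-bromobenzene] | O(c1cccc(Br)c1OCc1ccccc1)c1cccc(Br)c1OCc1ccccc1 | intermediate
8 | 3,3'-oxybis[2-(benzyloxy)phenol] | O(c1cccc(O)c1OCc1ccccc1)c1cccc(O)c1OCc1ccccc1 | intermediate
9 | 2,4-dihydroxybenzaldehyde | O=Cc1ccc(O)cc1O | starting material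
10 | 4-(benzyloxy)-2-hydroxybenzaldehyde | O=Cc1ccc(OCc2ccccc2)cc1O | intermediate
11 | 4-(benzyloxy)-2-(methoxymethoxy)benzaldehyde | O=Cc1ccc(OCc2ccccc2)cc1OCOC | intermediate
12 | [4-(benzyloxy)-2-(methoxymethoxy)phenyl]methanol | OCc1ccc(OCc2ccccc2)cc1OCOC | intermediate
13 | 4-(benzyloxy)-1-(bromomethyl)-2-(methoxymethoxy)benzene | BrCc1ccc(OCc2ccccc2)cc1OCOC | intermediate
14 | (S)-but-3-yn-2-ol | C[C@H](O)C#C | starting material
15 | bis(bromomagnesium) derivative of (S)-but-3-yn-2-ol (O-magnesium alkoxide, C-magnesium acetylide) | C[C@H](O[Mg]Br)C#C[Mg]Br | intermediate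
16 | (2S)-5-[4-(benzyloxy)-2-(methoxymethoxy)phenyl]pent-3-yn-2-ol | C[C@H](O)C#CCc1ccc(OCc2ccccc2)cc1OCOC | intermediate
17 | (2S,3E)-5-[4-(benzyloxy)-2-(methoxymethoxy)phenyl]pent-3-en-2-ol | C[C@H](O)/C=C/Cc1ccc(OCc2ccccc2)cc1OCOC | intermediate
18 | 2-(benzyloxy)-3-[2-(benzyloxy)-3-{[(2R,3E)-5-[4-(benzyloxy)-2-(methoxymethoxy)phenyl]pent-3-en-2-yl]oxy}phenoxy]phenol | O(c1cccc(O[C@H](C)/C=C/Cc2ccc(OCc3ccccc3)cc2OCOC)c1OCc1ccccc1)c1cccc(O)c1OCc1ccccc1 | intermediate
19 | 1,1'-oxybis{2-(benzyloxy)-3-[(2R,3E)-5-[4-(benzyloxy)-2-(methoxymethoxy)phenyl]pent-3-en-2-yl]oxybenzene} | O(c1cccc(O[C@H](C)/C=C/Cc2ccc(OCc3ccccc3)cc2OCOC)c1OCc1ccccc1)c1cccc(O[C@H](C)/C=C/Cc2ccc(OCc3ccccc3)cc2OCOC)c1OCc1ccccc1 | intermediate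
20 | 3,3'-oxybis{2-(benzyloxy)-6-[(2S,3E)-1-[4-(benzyloxy)-2-(methoxymethoxy)phenyl]pent-3-en-2-yl]cyclohexa-2,4-dien-1-one} (ring sp3 carbon transient, configuration left open) | O(C1=C(OCc2ccccc2)C(=O)C(C=C1)[C@@H](Cc1ccc(OCc2ccccc2)cc1OCOC)/C=C/C)C1=C(OCc2ccccc2)C(=O)C(C=C1)[C@@H](Cc1ccc(OCc2ccccc2)cc1OCOC)/C=C/C | intermediate
21 | bis(trimethylsilyl ether) of 22 | O(c1ccc([C@@H](Cc2ccc(OCc3ccccc3)cc2OCOC)/C=C/C)c(O[Si](C)(C)C)c1OCc1ccccc1)c1ccc([C@@H](Cc2ccc(OCc3ccccc3)cc2OCOC)/C=C/C)c(O[Si](C)(C)C)c1OCc1ccccc1 | intermediate
22 | 3,3'-oxybis{2-(benzyloxy)-6-[(2S,3E)-1-[4-(benzyloxy)-2-(methoxymethoxy)phenyl]pent-3-en-2-yl]phenol} | O(c1ccc([C@@H](Cc2ccc(OCc3ccccc3)cc2OCOC)/C=C/C)c(O)c1OCc1ccccc1)c1ccc([C@@H](Cc2ccc(OCc3ccccc3)cc2OCOC)/C=C/C)c(O)c1OCc1ccccc1 | intermediate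
23 | 1,1'-oxybis{2-(benzyloxy)-4-[(2S,3E)-1-[4-(benzyloxy)-2-(methoxymethoxy)phenyl]pent-3-en-2-yl]-3-methoxybenzene} | O(c1ccc([C@@H](Cc2ccc(OCc3ccccc3)cc2OCOC)/C=C/C)c(OC)c1OCc1ccccc1)c1ccc([C@@H](Cc2ccc(OCc3ccccc3)cc2OCOC)/C=C/C)c(OC)c1OCc1ccccc1 | intermediate
24 | 1,1'-oxybis{2-(benzyloxy)-4-[(1R)-2-[4-(benzyloxy)-2-(methoxymethoxy)phenyl]-1-(5-methyl-1,2,4-trioxolan-3-yl)ethyl]-3-methoxybenzene} (ozonide carbons as a mixture) | O(c1ccc([C@@H](Cc2ccc(OCc3ccccc3)cc2OCOC)C2OOC(C)O2)c(OC)c1OCc1ccccc1)c1ccc([C@@H](Cc2ccc(OCc3ccccc3)cc2OCOC)C2OOC(C)O2)c(OC)c1OCc1ccccc1 | intermediate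
25 | (2R,2'R)-2,2'-{oxybis[3-(benzyloxy)-2-methoxy-4,1-phenylene]}bis{3-[4-(benzyloxy)-2-(methoxymethoxy)phenyl]propan-1-ol} | O(c1ccc([C@@H](Cc2ccc(OCc3ccccc3)cc2OCOC)CO)c(OC)c1OCc1ccccc1)c1ccc([C@@H](Cc2ccc(OCc3ccccc3)cc2OCOC)CO)c(OC)c1OCc1ccccc1 | intermediate
26 | (2R,2'R)-2,2'-{oxybis[3-(benzyloxy)-2-methoxy-4,1-phenylene]}bis{3-[4-(benzyloxy)-2-hydroxyphenyl]propan-1-ol} | O(c1ccc([C@@H](Cc2ccc(OCc3ccccc3)cc2O)CO)c(OC)c1OCc1ccccc1)c1ccc([C@@H](Cc2ccc(OCc3ccccc3)cc2O)CO)c(OC)c1OCc1ccccc1 | intermediate
27 | (3R,3'R)-3,3'-{oxybis[3-(benzyloxy)-2-methoxy-4,1-phenylene]}bis[7-(benzyloxy)-3,4-dihydro-2H-chromene] | COc1c([C@@H]2COc3cc(OCc4ccccc4)ccc3C2)ccc(Oc2ccc([C@@H]3COc4cc(OCc5ccccc5)ccc4C3)c(OC)c2OCc2ccccc2)c1OCc1ccccc1 | intermediate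
28 | (3R,3'R)-3,3'-[oxybis(3-hydroxy-2-methoxy-4,1-phenylene)]bis(3,4-dihydro-2H-chromen-7-ol) | COc1c([C@@H]2COc3cc(O)ccc3C2)ccc(Oc2ccc([C@@H]3COc4cc(O)ccc4C3)c(OC)c2O)c1O | target

## Step count and least certain steps

Total step count: 19. Longest linear sequence: 14 steps (from 9 through steps 6 to 11 and 12 to 19); the ring B branch from 1 contributes steps 1 to 5.

**Step 14 (key step).** Three processes can divert material: migration through the benzyloxy-bearing C3' and onward to C5' (para rearrangement); thermal fragmentation of the secondary allyl ether into phenol and diene; and leakage through the pseudo-axial-methyl arrangement, which gives the opposite C3 configuration together with a Z-propenyl group. Each leak counts twice in a two-directional step and gives statistical mixtures of large, similar molecules that are hard to separate.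

Fallback: the rearrangement is moved to the monomer stage; it sets out from 6 and 17 and comes back to the route at 23. Phenol 6 is etherified with 17 under the conditions of step 13 to give 2-(benzyloxy)-1-bromo-3-[(2R,3E)-5-[4-(benzyloxy)-2-(methoxymethoxy)phenyl]pent-3-en-2-yl]oxybenzene F1. F1 is rearranged under the conditions of step 14 to 2-(benzyloxy)-3-bromo-6-[(2S,3E)-1-[4-(benzyloxy)-2-(methoxymethoxy)phenyl]pent-3-en-2-yl]phenol F2; the para isomer and the Z-propenyl isomer (which carries the wrong C3 configuration) are now single small compounds that can be removed. Methylation as in step 15 gives 2-(benzyloxy)-1-bromo-4-[(2S,3E)-1-[4-(benzyloxy)-2-(methoxymethoxy)phenyl]pent-3-en-2-yl]-3-methoxybenzene F3. Half of F3 is hydroxylated as in step 5 to 2-(benzyloxy)-4-[(2S,3E)-1-[4-(benzyloxy)-2-(methoxymethoxy)phenyl]pent-3-en-2-yl]-3-methoxyphenol F4, and F3 and F4 are joined by an Ullmann ether synthesis (CuI, picolinic acid, K3PO4, DMSO, 90 °C) to give 23.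

**Step 12 (and step 13, which repeats the reaction on the second phenol).** The allylic oxyphosphonium ion may ionise or be attacked at the alkene terminus (SN2'), which would erode the carbinol configuration or transpose the ether. Elimination to a diene would consume 17. The statistical spread of the first etherification over 8, 18 and 19 lowers the throughput of each pass.

Fallback: the ether centre is set at the alkyne stage, where Mitsunobu displacement is a clean SN2 reaction, and a Z-alkene is used; it sets out from 8 and 13 and comes back to the route at 22. (R)-But-3-yn-2-ol F5 is alkylated with 13 as in step 10 to (2R)-5-[4-(benzyloxy)-2-(methoxymethoxy)phenyl]pent-3-yn-2-ol F6. Mitsunobu reaction of two molecules of F6 with 8 (PPh3, DIAD, THF) gives, with inversion, 1,1'-oxybis{2-(benzyloxy)-3-[(2S)-5-[4-(benzyloxy)-2-(methoxymethoxy)phenyl]pent-3-yn-2-yl]oxybenzene} F7. Semi-hydrogenation (H2, Pd/CaCO3 poisoned with Pb(OAc)2, quinoline, EtOAc) gives 1,1'-oxybis{2-(benzyloxy)-3-[(2S,3Z)-5-[4-(benzyloxy)-2-(methoxymethoxy)phenyl]pent-3-en-2-yl]oxybenzene} F8. F8 is rearranged under the conditions of step 14: a Z-alkene with the S ether centre passes through the same methyl-pseudo-equatorial arrangement to the same S benzylic centre and E-propenyl group, so it gives 22. The competing pseudo-axial path is further disfavoured by the clash between the methyl group and the cis substituent, at the price of a somewhat higher temperature.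

**Step 16.** Ozone may over-oxidise the electron-rich rings and the benzylic ether positions once the alkenes are consumed, and C3 may epimerise if the α-aryl aldehyde lives long enough to enolise before reduction.

Fallback: the alkenes are cleaved without ozone; it sets out from 23 and comes back to the route at 25. Dihydroxylation (OsO4 cat., NMO, acetone/H2O) gives 1,1'-oxybis{2-(benzyloxy)-4-[(2R)-1-[4-(benzyloxy)-2-(methoxymethoxy)phenyl]-3,4-dihydroxypentan-2-yl]-3-methoxybenzene} F9 as a diastereomer mixture at the diol carbons. Glycol cleavage with NaIO4 on silica gel in CH2Cl2 at 0 °C gives (2R,2'R)-2,2'-{oxybis[3-(benzyloxy)-2-methoxy-4,1-phenylene]}bis{3-[4-(benzyloxy)-2-(methoxymethoxy)phenyl]propanal} F10, which is filtered directly into NaBH4 in MeOH at −20 °C to give 25.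

**Step 10.** The magnesium alkoxide may be benzylated on oxygen; the product, a skipped arylmethyl alkyne, may isomerise to an allene under the basic conditions; and the electron-rich benzylic bromide may self-condense in the presence of the magnesium halide.

Fallback: a neutral sp2–sp3 coupling that also makes the E-alkene directly; it sets out from 14 and 13 and comes back to the route at 17. Silylation (TBSCl, imidazole, DMF) gives tert-butyl{[(2S)-but-3-yn-2-yl]oxy}dimethylsilane F11. Syn-hydroboration (pinacolborane, Cp2Zr(H)Cl cat., Et3N) gives tert-butyldimethyl{[(2S,3E)-4-(4,4,5,5-tetramethyl-1,3,2-dioxaborolan-2-yl)but-3-en-2-yl]oxy}silane F12. Suzuki–Miyaura coupling with 13 (Pd(PPh3)4, K3PO4, THF/H2O, 60 °C) gives tert-butyl{[(2S,3E)-5-[4-(benzyloxy)-2-(methoxymethoxy)phenyl]pent-3-en-2-yl]oxy}dimethylsilane F13, and TBAF in THF then gives 17.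

**Step 4.** Transmetalation of the ortho-substituted boronic acid to copper may be slow and protodeboronation may take over, so conversion of two ortho-alkoxy partners may stall.

Fallback: an Ullmann coupling of protected monomers; it sets out from 6 and comes back to the route at 8. Protection (MOMCl, iPr2NEt) gives 2-(benzyloxy)-1-bromo-3-(methoxymethoxy)benzene F14. Half of F14 is hydroxylated as in step 5 to 2-(benzyloxy)-3-(methoxymethoxy)phenol F15. F14 and F15 are coupled (CuI, picolinic acid, K3PO4, DMSO, 90 °C) to 1,1'-oxybis[2-(benzyloxy)-3-(methoxymethoxy)benzene] F16, and acid methanolysis (HCl, MeOH) gives 8.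

## Further compounds

F1 | step 14 | 2-(benzyloxy)-1-bromo-3-[(2R,3E)-5-[4-(benzyloxy)-2-(methoxymethoxy)phenyl]pent-3-en-2-yl]oxybenzene | Brc1cccc(O[C@H](C)/C=C/Cc2ccc(OCc3ccccc3)cc2OCOC)c1OCc1ccccc1
F2 | step 14 | 2-(benzyloxy)-3-bromo-6-[(2S,3E)-1-[4-(benzyloxy)-2-(methoxymethoxy)phenyl]pent-3-en-2-yl]phenol | Brc1ccc([C@@H](Cc2ccc(OCc3ccccc3)cc2OCOC)/C=C/C)c(O)c1OCc1ccccc1
F3 | step 14 | 2-(benzyloxy)-1-bromo-4-[(2S,3E)-1-[4-(benzyloxy)-2-(methoxymethoxy)phenyl]pent-3-en-2-yl]-3-methoxybenzene | Brc1ccc([C@@H](Cc2ccc(OCc3ccccc3)cc2OCOC)/C=C/C)c(OC)c1OCc1ccccc1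
F4 | step 14 | 2-(benzyloxy)-4-[(2S,3E)-1-[4-(benzyloxy)-2-(methoxymethoxy)phenyl]pent-3-en-2-yl]-3-methoxyphenol | Oc1ccc([C@@H](Cc2ccc(OCc3ccccc3)cc2OCOC)/C=C/C)c(OC)c1OCc1ccccc1
F5 | step 12 | (R)-but-3-yn-2-ol | C[C@@H](O)C#C
F6 | step 12 | (2R)-5-[4-(benzyloxy)-2-(methoxymethoxy)phenyl]pent-3-yn-2-ol | C[C@@H](O)C#CCc1ccc(OCc2ccccc2)cc1OCOC
F7 | step 12 | 1,1'-oxybis{2-(benzyloxy)-3-[(2S)-5-[4-(benzyloxy)-2-(methoxymethoxy)phenyl]pent-3-yn-2-yl]oxybenzene} | O(c1cccc(O[C@@H](C)C#CCc2ccc(OCc3ccccc3)cc2OCOC)c1OCc1ccccc1)c1cccc(O[C@@H](C)C#CCc2ccc(OCc3ccccc3)cc2OCOC)c1OCc1ccccc1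
F8 | step 12 | 1,1'-oxybis{2-(benzyloxy)-3-[(2S,3Z)-5-[4-(benzyloxy)-2-(methoxymethoxy)phenyl]pent-3-en-2-yl]oxybenzene} | O(c1cccc(O[C@@H](C)/C=C\Cc2ccc(OCc3ccccc3)cc2OCOC)c1OCc1ccccc1)c1cccc(O[C@@H](C)/C=C\Cc2ccc(OCc3ccccc3)cc2OCOC)c1OCc1ccccc1
F9 | step 16 | 1,1'-oxybis{2-(benzyloxy)-4-[(2R)-1-[4-(benzyloxy)-2-(methoxymethoxy)phenyl]-3,4-dihydroxypentan-2-yl]-3-methoxybenzene} (diol carbons as a mixture) | O(c1ccc([C@@H](Cc2ccc(OCc3ccccc3)cc2OCOC)C(O)C(C)O)c(OC)c1OCc1ccccc1)c1ccc([C@@H](Cc2ccc(OCc3ccccc3)cc2OCOC)C(O)C(C)O)c(OC)c1OCc1ccccc1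
F10 | step 16 | (2R,2'R)-2,2'-{oxybis[3-(benzyloxy)-2-methoxy-4,1-phenylene]}bis{3-[4-(benzyloxy)-2-(methoxymethoxy)phenyl]propanal} | O(c1ccc([C@@H](Cc2ccc(OCc3ccccc3)cc2OCOC)C=O)c(OC)c1OCc1ccccc1)c1ccc([C@@H](Cc2ccc(OCc3ccccc3)cc2OCOC)C=O)c(OC)c1OCc1ccccc1
F11 | step 10 | tert-butyl{[(2S)-but-3-yn-2-yl]oxy}dimethylsilane | C[C@H](O[Si](C)(C)C(C)(C)C)C#C
F12 | step 10 | tert-butyldimethyl{[(2S,3E)-4-(4,4,5,5-tetramethyl-1,3,2-dioxaborolan-2-yl)but-3-en-2-yl]oxy}silane | C[C@H](O[Si](C)(C)C(C)(C)C)/C=C/B1OC(C)(C)C(C)(C)O1
F13 | step 10 | tert-butyl{[(2S,3E)-5-[4-(benzyloxy)-2-(methoxymethoxy)phenyl]pent-3-en-2-yl]oxy}dimethylsilane | C[C@H](O[Si](C)(C)C(C)(C)C)/C=C/Cc1ccc(OCc2ccccc2)cc1OCOC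
F14 | step 4 | 2-(benzyloxy)-1-bromo-3-(methoxymethoxy)benzene | COCOc1cccc(Br)c1OCc1ccccc1
F15 | step 4 | 2-(benzyloxy)-3-(methoxymethoxy)phenol | COCOc1cccc(O)c1OCc1ccccc1
F16 | step 4 | 1,1'-oxybis[2-(benzyloxy)-3-(methoxymethoxy)benzene] | O(c1cccc(OCOC)c1OCc1ccccc1)c1cccc(OCOC)c1OCc1ccccc1
A1 | alternative 1 | bis(3-arylcyclobutanone) on the ring B diaryl ether core | COc1c(C2CC(=O)C2)ccc(Oc2ccc(C3CC(=O)C3)c(OC)c2OCc2ccccc2)c1OCc1ccccc1
A2 | alternative 1 | bis(β-aryl-γ-butyrolactone) | COc1c([C@@H]2COC(=O)C2)ccc(Oc2ccc([C@@H]3COC(=O)C3)c(OC)c2OCc2ccccc2)c1OCc1ccccc1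
A3 | alternative 2 | bis[2-aryl-3-(dimethylamino)acrolein] (bis-enaminal) | COc1c(C(C=O)=CN(C)C)ccc(Oc2ccc(C(C=O)=CN(C)C)c(OC)c2OCc2ccccc2)c1OCc1ccccc1
A4 | alternative 2 | resorcinol | Oc1cccc(O)c1
A5 | alternative 2 | bis(7-hydroxyisoflavylium) dichloride | COc1c(-c2c[o+]c3cc(O)ccc3c2)ccc(Oc2ccc(-c3c[o+]c4cc(O)ccc4c3)c(OC)c2OCc2ccccc2)c1OCc1ccccc1.[Cl-].[Cl-]
A6 | alternative 2 | bis(7-hydroxyisoflav-3-ene) | COc1c(C2=Cc3ccc(O)cc3OC2)ccc(Oc2ccc(C3=Cc4ccc(O)cc4OC3)c(OC)c2OCc2ccccc2)c1OCc1ccccc1
A7 | alternative 3 | ring B bis(pinacol boronate) with boron at C1' | COc1c(B2OC(C)(C)C(C)(C)O2)ccc(Oc2ccc(B3OC(C)(C)C(C)(C)O3)c(OC)c2OCc2ccccc2)c1OCc1ccccc1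
A8 | alternative 3 | vinyllithium | [Li]C=C
A9 | alternative 3 | 4-(benzyloxy)-2-(methoxymethoxy)phenyl trifluoromethanesulfonate | COCOc1cc(OCc2ccccc2)ccc1OS(=O)(=O)C(F)(F)F
A10 | alternative 3 | bis(secondary benzylic pinacol boronate) | COc1c([C@@H](Cc2ccc(OCc3ccccc3)cc2OCOC)B2OC(C)(C)C(C)(C)O2)ccc(Oc2ccc([C@@H](Cc3ccc(OCc4ccccc4)cc3OCOC)B3OC(C)(C)C(C)(C)O3)c(OC)c2OCc2ccccc2)c1OCc1ccccc1
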